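The readings are simulated with constants of no real substance; scatter was added.

The vessel is closed and stirred, with the gas phase above it held at 0.10 mM. I want the flask charged with 1.0 mM of substrate.

the same everywhere: gas phase 0.10 mM (held)
- noon: substrate 0.50 mM; run made earlier
- summer: substrate 2 mM; run made earlier
- flask: substrate 1.0 mM; time 5.0 min

- noon (time / min: target / %, substrate / %): 0.250: 21.9, 75.4; 0.833: 45.0, 39.5; 1.33: 46.4, 21.8; 2.00: 40.1, 12.0; 3.00: 27.2, 4.6; 4.00: 16.6, 1.4; 5.00: 8.1, 2.5
- summer (time / min: target / %, substrate / %): 0.417: 29.9, 65.3; 0.667: 39.5, 51.0; 1.00: 47.1, 36.8; 1.33: 47.8, 25.6; 2.00: 42.0, 12.7; 3.00: 28.0, 3.1; 5.00: 10.7, 1.0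

(readings scatter by 1 percentage point)

- the target standing at 5.0 min, as a percentage of the substrate charged
- concentration of dissolved gas in solution at 80 s, in percent of saturation
- the change that raises the amount of target at 5.0 min, in percent of the substrate charged most ("none" if none brings more than 2 percentage points) (theta / zeta / none)
- amount of target at 5.0 min, in percent of the substrate charged, after theta

I work with the fraction left, rung by rung. The first rung is the gas. In the noon run, the substrate left at 0.250 min gives 1.13 min⁻¹, and at 0.833 min it gives 1.12 min⁻¹. No lag shows, so I take the gas as in solution within that first reading.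

The second rung is the substrate. The summer run gives 1.00 min⁻¹, slower than noon. The mean is 1.06 min⁻¹, a half-life of 0.654 min. I expect 0.506% of the substrate left at 5.0 min.

The third rung is the target. Summing both runs, it falls from 55.2% at 3.00 min to 18.8% at 5.00 min, which gives 0.539 min⁻¹. This is the tail constant: the logarithm of the target's fraction left, per minute, late in a run. It is a pseudo-first-order constant, and it is smaller than the substrate's.

The flask's charge lies between the two runs, so I take the mean of their last readings, 9.40%. I read the slowing as gas deficit, 0.0770 mM⁻¹. I take both substrate and target as using gas, and at 80 s the load is 0.477 mM. So c(dissolved gas) stands near 96.5% of saturation. With doubled transfer I reckon a deficit of 1.77% of saturation, and that gives 8.96%. Doubled saturation doubles the tail constant and gives 0.635%. Neither gains, so I say none.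

The forecast gives 10%, 97%, 9.7% and none, since “gas transfer looks fast”; its three numbers stand above mine.

    gas phase ⇌ dissolved gas, rate k1*(csat - [dissolved gas]) (kL = 2.50 s⁻¹)
    substrate + dissolved gas → target (k = 190 M⁻¹ s⁻¹)
    dissolved gas + target → over-reacted product (k = 110 M⁻¹ s⁻¹)

The flask gives 8.64% and 96.3%, and 8.30% after doubled transfer; the best change is none, at −0.34 percentage points for theta and −8.3 points for zeta. The target's half-life by over-reaction is 1.1 min at 1.09 min, short against 5.0 min. At 5.0 min the flask holds 91.0% over-reacted product. Carried by the tail constant, the flask's 33.5% of target at 2.50 min comes to 8.71% at 5.0 min. Carried on from 8.64% to 8.0 min, the tail constant gives 1.71%, and that neighbour flask holds 1.30%.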